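**Retrosynthetic overview**

- The last skeletal bond is C2'–C3' of the side chain: an sp3–sp2 Negishi coupling joins a (2S)-2-(2-iodoethyl)chroman to an all-E C39 alkenyl iodide, and the silyl group on O6 is removed at the end.
- The route rests on C2 of the dihydropyran ring. It carries O1, a methyl group, ring carbon C3 and side-chain carbon C1' and no hydrogen, so closing O1–C2 by oxypalladation of a 2-(3-methylbut-3-enyl)phenol leaves palladium on C1' with no β-hydrogen, free to take up CO and form C1'–C2'.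
- Ring order: the benzene ring is bought as 2,3-dimethylhydroquinone; the dihydropyran ring is the only ring formed, in the key step, together with the C2 stereocentre.
- The phenol precursor comes from the hydroquinone by mono-silylation, ortho-formylation, Wittig enone formation, hydrogenation and methylenation.
- The C39 iodide comes from geranylgeranyl phenyl sulfone and a farnesol-derived ω-bromo silyl-enyne (sulfone alkylation, reductive desulfonylation), then alkyne desilylation and methylalumination–iodination.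

Key step: step 6

Assumption (chemistry): the (S,S)-benzyl bis(oxazoline) ligand is taken to be the enantiomer that closes the ring to the (2S)-configured chromanylacetate; should the sense of induction prove opposite, its mirror-image ligand is used and nothing else changes.

**Route**

Step 1
Reactants: 1 2,3-dimethylhydroquinone
Product: 2 4-(tert-butyldimethylsilyloxy)-2,3-dimethylphenol
Conditions: TBSCl (1.0 equiv), imidazole (2.2 equiv), DMF, 0 °C → rt, argon
Reagents that add atoms: tert-butyldimethylsilyl chloride, CC(C)(C)[Si](C)(C)Cl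
Why: Silylation of a phenol with a silyl chloride and imidazole, in which the two hydroxyls of 1 are equivalent by symmetry so that only one mono-ether can form and is separated from recovered diol and bis-ether.

Step 2
Reactants: 2 4-(tert-butyldimethylsilyloxy)-2,3-dimethylphenol
Product: 3 5-(tert-butyldimethylsilyloxy)-2-hydroxy-3,4-dimethylbenzaldehyde
Conditions: MgCl2 (2 equiv), Et3N (4 equiv), paraformaldehyde (6 equiv), MeCN, reflux
Reagents that add atoms: paraformaldehyde (as formaldehyde), C=O
Why: Casnati–Skattebøl ortho-formylation through the magnesium phenoxide delivers formaldehyde only to the carbon next to the free hydroxyl, and the sole open ortho position is C6 because C2 carries a methyl group.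

Step 3
Reactants: 3 5-(tert-butyldimethylsilyloxy)-2-hydroxy-3,4-dimethylbenzaldehyde
Product: 4 (3E)-4-[5-(tert-butyldimethylsilyloxy)-2-hydroxy-3,4-dimethylphenyl]but-3-en-2-one
Conditions: Ph3P=CHC(O)CH3 (1.3 equiv), toluene, 90 °C
Reagents that add atoms: 1-(triphenylphosphoranylidene)propan-2-one, CC(=O)C=P(c1ccccc1)(c1ccccc1)c1ccccc1
Why: Wittig olefination with a stabilised ylide should give the E-enone under neutral conditions, which spares the aryl silyl ether that a hydroxide-mediated aldol condensation with acetone would cleave.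

Step 4
Reactants: 4 (3E)-4-[5-(tert-butyldimethylsilyloxy)-2-hydroxy-3,4-dimethylphenyl]but-3-en-2-one
Product: 5 4-[5-(tert-butyldimethylsilyloxy)-2-hydroxy-3,4-dimethylphenyl]butan-2-one
Conditions: H2 (1 atm), 10% Pd/C, EtOAc, rt
Reagents that add atoms: none
Why: Heterogeneous catalytic hydrogenation saturates the conjugated alkene far faster than it touches the ketone, the arene or the silyl ether.

Step 5
Reactants: 5 4-[5-(tert-butyldimethylsilyloxy)-2-hydroxy-3,4-dimethylphenyl]butan-2-one
Product: 6 4-(tert-butyldimethylsilyloxy)-2,3-dimethyl-6-(3-methylbut-3-enyl)phenol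
Conditions: Ph3PCH3Br (3.2 equiv), n-BuLi (3.0 equiv), THF, 0 °C → rt
Reagents that add atoms: methyltriphenylphosphonium bromide, C[P+](c1ccccc1)(c1ccccc1)c1ccccc1.[Br-]
Why: Wittig methylenation of the methyl ketone installs the 1,1-disubstituted alkene, the excess of preformed ylide covering the equivalent that the acidic phenol consumes.

Step 6
Reactants: 6 4-(tert-butyldimethylsilyloxy)-2,3-dimethyl-6-(3-methylbut-3-enyl)phenol
Product: 7 methyl 2-[(2S)-6-(tert-butyldimethylsilyloxy)-2,7,8-trimethylchroman-2-yl]acetate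
Conditions: Pd(OCOCF3)2 (5 mol%), (S,S)-Bn-BOXAX [(Sa)-2,2'-bis((4S)-4-benzyl-4,5-dihydrooxazol-2-yl)-1,1'-binaphthyl] (20 mol%), p-benzoquinone (4 equiv), CO (1 atm), MeOH, rt
Reagents that add atoms: carbon monoxide, [C-]#[O+]; methanol, CO
Why: The ligated palladium trifluoroacetate (divalent palladium) coordinates the terminal alkene of 6 and the phenolic oxygen adds to its disubstituted carbon, closing O1–C2; the σ-alkyl complex formed has palladium on C1', next to the fully substituted C2, so it persists long enough to insert CO, and methanol cleaves the acyl complex to the methyl ester (new C1'–C2' bond) while p-benzoquinone returns zerovalent palladium to the divalent state. The closest known reaction type is the enantioselective domino Wacker cyclisation–carbonylation of 2-(3-methylbut-3-enyl)phenols with Pd(OCOCF3)2 and binaphthyl bis(oxazoline) ligands. The dihydropyran ring closes in a 6-exo-trig oxypalladation. The C2 stereocentre is set in that event by the C2-symmetric ligand, which lets the phenol reach only one enantioface of the bound alkene. The step needs carbonylative capture to win over Wacker-type β-hydride elimination and 6-exo closure to win over 7-endo closure; the first is secured by the absence of hydrogen on C2 and the second by attack at the more substituted alkene carbon through a six-membered transition state.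

Step 7
Reactants: 7 methyl 2-[(2S)-6-(tert-butyldimethylsilyloxy)-2,7,8-trimethylchroman-2-yl]acetate
Product: 8 2-[(2S)-6-(tert-butyldimethylsilyloxy)-2,7,8-trimethylchroman-2-yl]ethanol
Conditions: i-Bu2AlH (2.5 equiv), CH2Cl2, −78 → 0 °C; aq. potassium sodium tartrate
Reagents that add atoms: none
Why: Hydride reduction of the ester to the primary alcohol with i-Bu2AlH at low temperature should leave the aryl silyl ether and the quaternary C2 stereocentre untouched.

Step 8
Reactants: 8 2-[(2S)-6-(tert-butyldimethylsilyloxy)-2,7,8-trimethylchroman-2-yl]ethanol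
Product: 9 (2S)-6-(tert-butyldimethylsilyloxy)-2-(2-iodoethyl)-2,7,8-trimethylchroman
Conditions: I2 (1.3 equiv), PPh3 (1.3 equiv), imidazole (1.5 equiv), CH2Cl2, 0 °C → rt
Reagents that add atoms: iodine, II
Why: Appel-type iodination converts the unhindered primary alcohol into the iodide by SN2 displacement of the oxyphosphonium group, with no bearing on C2.

Step 9
Reactants: 10 (2E,6E)-farnesol
Product: 11 (2E,6E)-farnesyl bromide
Conditions: PBr3 (0.4 equiv), Et2O, −10 → 0 °C; used crude
Reagents that add atoms: phosphorus tribromide, BrP(Br)Br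
Why: Bromination of a primary allylic alcohol with PBr3 at low temperature proceeds by SN2 displacement without allylic transposition or loss of the E geometry.

Step 10
Reactants: 11 (2E,6E)-farnesyl bromide
Product: 12 trimethyl[(5E,9E)-6,10,14-trimethylpentadeca-5,9,13-trien-1-ynyl]silane
Conditions: 1-(trimethylsilyl)propyne (1.3 equiv), n-BuLi (1.25 equiv), THF, −78 → −20 °C; then 11, −78 °C → rt
Reagents that add atoms: 1-(trimethylsilyl)propyne, CC#C[Si](C)(C)C
Why: SN2 alkylation of the propargylic lithium reagent at the primary allylic carbon of 11 adds the three-carbon alkyne unit, the silyl group directing bond formation to the propargyl and not the allenyl terminus.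

Step 11
Reactants: 12 trimethyl[(5E,9E)-6,10,14-trimethylpentadeca-5,9,13-trien-1-ynyl]silane
Product: 13 (2E,6E,10E)-2,6,10-trimethyl-15-(trimethylsilyl)pentadeca-2,6,10-trien-14-yn-1-ol
Conditions: SeO2 (0.2 equiv), t-BuOOH (3 equiv), salicylic acid (0.1 equiv), CH2Cl2, 0 °C → rt; stopped at partial conversion, 12 recycled
Reagents that add atoms: selenium dioxide, O=[Se]=O; tert-butyl hydroperoxide, CC(C)(C)OO
Why: Riley allylic oxidation proceeds by an ene reaction and a 2,3-sigmatropic shift that should oxidise the E-methyl group of the terminal isopropylidene unit, the most accessible trisubstituted alkene, to the E-allylic alcohol.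

Step 12
Reactants: 13 (2E,6E,10E)-2,6,10-trimethyl-15-(trimethylsilyl)pentadeca-2,6,10-trien-14-yn-1-ol
Product: 14 [(5E,9E,13E)-15-bromo-6,10,14-trimethylpentadeca-5,9,13-trien-1-ynyl]trimethylsilane
Conditions: CBr4 (1.2 equiv), PPh3 (1.25 equiv), CH2Cl2, 0 °C; used directly
Reagents that add atoms: carbon tetrabromide, BrC(Br)(Br)Br
Why: Appel bromination of the primary allylic alcohol under neutral conditions should give the primary allylic bromide with the E-alkene and the silylalkyne unchanged.

Step 13
Reactants: 15 (2E,6E,10E)-geranylgeraniol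
Product: 16 (2E,6E,10E)-geranylgeranyl bromide
Conditions: PBr3 (0.4 equiv), Et2O, −10 → 0 °C; used crude
Reagents that add atoms: phosphorus tribromide, BrP(Br)Br
Why: The same SN2 bromination of a primary allylic alcohol as in step 9 keeps the position and geometry of the C2 alkene.

Step 14
Reactants: 16 (2E,6E,10E)-geranylgeranyl bromide
Product: 17 (2E,6E,10E)-geranylgeranyl phenyl sulfone
Conditions: PhSO2Na (1.5 equiv), DMF, rt
Reagents that add atoms: sodium benzenesulfinate, [Na+].[O-]S(=O)c1ccccc1
Why: S-alkylation of the sulfinate by the primary allylic bromide (SN2) gives the allylic sulfone whose C1 is acidic enough for the chain-joining step.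

Step 15
Reactants: 17 (2E,6E,10E)-geranylgeranyl phenyl sulfone; 14 [(5E,9E,13E)-15-bromo-6,10,14-trimethylpentadeca-5,9,13-trien-1-ynyl]trimethylsilane
Product: 19 trimethyl[(5E,9E,13E,17E,21E,25E)-6,10,14,18,22,26,30-heptamethyl-16-(phenylsulfonyl)hentriaconta-5,9,13,17,21,25,29-heptaen-1-ynyl]silane (racemic at C16), via lithiated sulfone 18 (not isolated)
Conditions: n-BuLi (1.05 equiv), THF/DMPU, −78 °C; then 14 (1.0 equiv), −78 → −30 °C
Reagents that add atoms: none
Why: Biellmann-type sulfone alkylation, in which the sulfone-stabilised allylic carbanion attacks the primary allylic bromide through its α-carbon in an SN2 reaction, joins the C20 and C18 chains without touching any alkene, the new sulfonyl-bearing centre being racemic and removed in the next step.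

Step 16
Reactants: 19 trimethyl[(5E,9E,13E,17E,21E,25E)-6,10,14,18,22,26,30-heptamethyl-16-(phenylsulfonyl)hentriaconta-5,9,13,17,21,25,29-heptaen-1-ynyl]silane
Product: 20 trimethyl[(5E,9E,13E,17E,21E,25E)-6,10,14,18,22,26,30-heptamethylhentriaconta-5,9,13,17,21,25,29-heptaen-1-ynyl]silane
Conditions: Pd(dppp)Cl2 (5 mol%), LiBHEt3 (2.2 equiv), THF, 0 °C
Reagents that add atoms: none
Why: In this palladium-catalysed reductive desulfonylation, zerovalent palladium ionises the allylic sulfone to a π-allyl complex and hydride from LiBHEt3 is delivered to the less substituted terminus, which should keep the trisubstituted E-alkene in place.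

Step 17
Reactants: 20 trimethyl[(5E,9E,13E,17E,21E,25E)-6,10,14,18,22,26,30-heptamethylhentriaconta-5,9,13,17,21,25,29-heptaen-1-ynyl]silane
Product: 21 (5E,9E,13E,17E,21E,25E)-6,10,14,18,22,26,30-heptamethylhentriaconta-5,9,13,17,21,25,29-heptaen-1-yne
Conditions: K2CO3 (0.5 equiv), MeOH/THF, rt
Reagents that add atoms: none
Why: Base-catalysed methanolysis of the alkynyl C–Si bond (protodesilylation) frees the terminal alkyne and leaves the polyene untouched.

Step 18
Reactants: 21 (5E,9E,13E,17E,21E,25E)-6,10,14,18,22,26,30-heptamethylhentriaconta-5,9,13,17,21,25,29-heptaen-1-yne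
Product: 23 (1E,5E,9E,13E,17E,21E,25E)-1-iodo-2,6,10,14,18,22,26,30-octamethylhentriaconta-1,5,9,13,17,21,25,29-octaene, via alkenyldimethylalane 22 (not isolated)
Conditions: AlMe3 (2.5 equiv), Cp2ZrCl2 (0.5 equiv), CH2Cl2, 0 °C → rt; then I2, THF, −30 → 0 °C
Reagents that add atoms: trimethylaluminium, C[Al](C)C; iodine, II
Why: Negishi zirconium-catalysed methylalumination adds methyl and aluminium syn across the terminal alkyne with methyl on the internal carbon, and iodinolysis of the C–Al bond with retention should give the E-alkenyl iodide while the isolated trisubstituted alkenes stay inert.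

Step 19
Reactants: 9 (2S)-6-(tert-butyldimethylsilyloxy)-2-(2-iodoethyl)-2,7,8-trimethylchroman; 23 (1E,5E,9E,13E,17E,21E,25E)-1-iodo-2,6,10,14,18,22,26,30-octamethylhentriaconta-1,5,9,13,17,21,25,29-octaene
Product: 25 (2R)-6-(tert-butyldimethylsilyloxy)-2,7,8-trimethyl-2-[(3E,7E,11E,15E,19E,23E,27E)-4,8,12,16,20,24,28,32-octamethyltritriaconta-3,7,11,15,19,23,27,31-octaenyl]chroman, via alkylzinc iodide 24 (not isolated)
Conditions: Zn dust (activated with BrCH2CH2Br and Me3SiCl), LiCl, THF, 40 °C; then 23 (0.9 equiv), Pd(dppf)Cl2 (5 mol%), THF, rt → 45 °C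
Reagents that add atoms: none
Why: Negishi sp3–sp2 cross-coupling, in which LiCl-promoted zinc insertion into the primary iodide gives an alkylzinc that transmetalates to the alkenylpalladium iodide formed from 23, should form C2'–C3' with retention of the E geometry and without involving C2.

Step 20
Reactants: 25 (2R)-6-(tert-butyldimethylsilyloxy)-2,7,8-trimethyl-2-[(3E,7E,11E,15E,19E,23E,27E)-4,8,12,16,20,24,28,32-octamethyltritriaconta-3,7,11,15,19,23,27,31-octaenyl]chroman
Product: 26 plastochromanol 8
Conditions: Bu4NF (1.2 equiv), THF, 0 °C, argon; aqueous work-up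
Reagents that add atoms: none
Why: Fluoride-mediated desilylation of the aryl silyl ether frees the C6 phenol under conditions that affect neither the polyene nor the C2 stereocentre.

**Compound list**

1 | 2,3-dimethylhydroquinone | Cc1c(O)ccc(O)c1C | starting material
2 | 4-(tert-butyldimethylsilyloxy)-2,3-dimethylphenol | Cc1c(O)ccc(O[Si](C)(C)C(C)(C)C)c1C | intermediate
3 | 5-(tert-butyldimethylsilyloxy)-2-hydroxy-3,4-dimethylbenzaldehyde | O=Cc1cc(O[Si](C)(C)C(C)(C)C)c(C)c(C)c1O | intermediate
4 | (3E)-4-[5-(tert-butyldimethylsilyloxy)-2-hydroxy-3,4-dimethylphenyl]but-3-en-2-one | CC(=O)/C=C/c1cc(O[Si](C)(C)C(C)(C)C)c(C)c(C)c1O | intermediate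
5 | 4-[5-(tert-butyldimethylsilyloxy)-2-hydroxy-3,4-dimethylphenyl]butan-2-one | CC(=O)CCc1cc(O[Si](C)(C)C(C)(C)C)c(C)c(C)c1O | intermediate
6 | 4-(tert-butyldimethylsilyloxy)-2,3-dimethyl-6-(3-methylbut-3-enyl)phenol | C=C(C)CCc1cc(O[Si](C)(C)C(C)(C)C)c(C)c(C)c1O | intermediate
7 | methyl 2-[(2S)-6-(tert-butyldimethylsilyloxy)-2,7,8-trimethylchroman-2-yl]acetate | COC(=O)C[C@]1(C)CCc2cc(O[Si](C)(C)C(C)(C)C)c(C)c(C)c2O1 | intermediate
8 | 2-[(2S)-6-(tert-butyldimethylsilyloxy)-2,7,8-trimethylchroman-2-yl]ethanol | OCC[C@]1(C)CCc2cc(O[Si](C)(C)C(C)(C)C)c(C)c(C)c2O1 | intermediate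
9 | (2S)-6-(tert-butyldimethylsilyloxy)-2-(2-iodoethyl)-2,7,8-trimethylchroman | ICC[C@]1(C)CCc2cc(O[Si](C)(C)C(C)(C)C)c(C)c(C)c2O1 | intermediate
10 | (2E,6E)-farnesol | CC(C)=CCC/C(C)=C/CC/C(C)=C/CO | starting material
11 | (2E,6E)-farnesyl bromide | CC(C)=CCC/C(C)=C/CC/C(C)=C/CBr | intermediate
12 | trimethyl[(5E,9E)-6,10,14-trimethylpentadeca-5,9,13-trien-1-ynyl]silane | CC(C)=CCC/C(C)=C/CC/C(C)=C/CCC#C[Si](C)(C)C | intermediate
13 | (2E,6E,10E)-2,6,10-trimethyl-15-(trimethylsilyl)pentadeca-2,6,10-trien-14-yn-1-ol | OC/C(C)=C/CC/C(C)=C/CC/C(C)=C/CCC#C[Si](C)(C)C | intermediate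
14 | [(5E,9E,13E)-15-bromo-6,10,14-trimethylpentadeca-5,9,13-trien-1-ynyl]trimethylsilane | BrC/C(C)=C/CC/C(C)=C/CC/C(C)=C/CCC#C[Si](C)(C)C | intermediate
15 | (2E,6E,10E)-geranylgeraniol | CC(C)=CCC/C(C)=C/CC/C(C)=C/CC/C(C)=C/CO | starting material
16 | (2E,6E,10E)-geranylgeranyl bromide | CC(C)=CCC/C(C)=C/CC/C(C)=C/CC/C(C)=C/CBr | intermediate
17 | (2E,6E,10E)-geranylgeranyl phenyl sulfone | CC(C)=CCC/C(C)=C/CC/C(C)=C/CC/C(C)=C/CS(=O)(=O)c1ccccc1 | intermediate
18 | lithiated sulfone, [(2E,6E,10E)-3,7,11,15-tetramethyl-1-(phenylsulfonyl)hexadeca-2,6,10,14-tetraenyl]lithium | CC(C)=CCC/C(C)=C/CC/C(C)=C/CC/C(C)=C/C([Li])S(=O)(=O)c1ccccc1 | intermediate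
19 | trimethyl[(5E,9E,13E,17E,21E,25E)-6,10,14,18,22,26,30-heptamethyl-16-(phenylsulfonyl)hentriaconta-5,9,13,17,21,25,29-heptaen-1-ynyl]silane (racemic at C16) | CC(C)=CCC/C(C)=C/CC/C(C)=C/CC/C(C)=C/C(C/C(C)=C/CC/C(C)=C/CC/C(C)=C/CCC#C[Si](C)(C)C)S(=O)(=O)c1ccccc1 | intermediate
20 | trimethyl[(5E,9E,13E,17E,21E,25E)-6,10,14,18,22,26,30-heptamethylhentriaconta-5,9,13,17,21,25,29-heptaen-1-ynyl]silane | CC(C)=CCC/C(C)=C/CC/C(C)=C/CC/C(C)=C/CC/C(C)=C/CC/C(C)=C/CC/C(C)=C/CCC#C[Si](C)(C)C | intermediate
21 | (5E,9E,13E,17E,21E,25E)-6,10,14,18,22,26,30-heptamethylhentriaconta-5,9,13,17,21,25,29-heptaen-1-yne | CC(C)=CCC/C(C)=C/CC/C(C)=C/CC/C(C)=C/CC/C(C)=C/CC/C(C)=C/CC/C(C)=C/CCC#C | intermediate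
22 | alkenyldimethylalane, dimethyl[(1E,5E,9E,13E,17E,21E,25E)-2,6,10,14,18,22,26,30-octamethylhentriaconta-1,5,9,13,17,21,25,29-octaenyl]alumane | CC(C)=CCC/C(C)=C/CC/C(C)=C/CC/C(C)=C/CC/C(C)=C/CC/C(C)=C/CC/C(C)=C/CC/C(C)=C/[Al](C)C | intermediate
23 | (1E,5E,9E,13E,17E,21E,25E)-1-iodo-2,6,10,14,18,22,26,30-octamethylhentriaconta-1,5,9,13,17,21,25,29-octaene | CC(C)=CCC/C(C)=C/CC/C(C)=C/CC/C(C)=C/CC/C(C)=C/CC/C(C)=C/CC/C(C)=C/CC/C(C)=C/I | intermediate
24 | alkylzinc iodide, {2-[(2S)-6-(tert-butyldimethylsilyloxy)-2,7,8-trimethylchroman-2-yl]ethyl}zinc iodide | I[Zn]CC[C@]1(C)CCc2cc(O[Si](C)(C)C(C)(C)C)c(C)c(C)c2O1 | intermediate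
25 | (2R)-6-(tert-butyldimethylsilyloxy)-2,7,8-trimethyl-2-[(3E,7E,11E,15E,19E,23E,27E)-4,8,12,16,20,24,28,32-octamethyltritriaconta-3,7,11,15,19,23,27,31-octaenyl]chroman | CC(C)=CCC/C(C)=C/CC/C(C)=C/CC/C(C)=C/CC/C(C)=C/CC/C(C)=C/CC/C(C)=C/CC/C(C)=C/CC[C@]1(C)CCc2cc(O[Si](C)(C)C(C)(C)C)c(C)c(C)c2O1 | intermediate
26 | plastochromanol 8, (2R)-2,7,8-trimethyl-2-[(3E,7E,11E,15E,19E,23E,27E)-4,8,12,16,20,24,28,32-octamethyltritriaconta-3,7,11,15,19,23,27,31-octaenyl]chroman-6-ol | CC(C)=CCC/C(C)=C/CC/C(C)=C/CC/C(C)=C/CC/C(C)=C/CC/C(C)=C/CC/C(C)=C/CC/C(C)=C/CC[C@]1(C)CCc2cc(O)c(C)c(C)c2O1 | target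

**Step count**

Total: 20 steps. Longest linear sequence: 10 steps (steps 1–8, 19, 20 from 1; the line from 10 through steps 9–12 and 15–20 is equally long).

**Steps most likely to fail**

Step 6. Enantioface selection may be incomplete, or CO may reduce divalent palladium to inactive metal faster than the quinone reoxidises it, so that turnover stops; slow methanolysis of the aryl silyl ether is a lesser concern. The fallback sets out from 6 and comes back at 8. The same oxypalladation is terminated by a Heck reaction in place of carbonylation: 6 with methyl acrylate, Pd(OCOCF3)2, the same ligand and p-benzoquinone in CH2Cl2 without CO should give methyl (2E)-4-[(2S)-6-(tert-butyldimethylsilyloxy)-2,7,8-trimethylchroman-2-yl]but-2-enoate F1. Lemieux–Johnson cleavage of the enoate alkene (catalytic OsO4, NaIO4, 2,6-lutidine, dioxane/water) should give 2-[(2S)-6-(tert-butyldimethylsilyloxy)-2,7,8-trimethylchroman-2-yl]acetaldehyde F2, and NaBH4 in MeOH reduces it to alcohol 8.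

Step 11. Oxidation at internal allylic positions and over-oxidation of the product to the enal may compete with the terminal ene reaction, so that little E-alcohol is obtained at useful conversion. The fallback sets out from 12 and comes back at 13, replacing direct C–H oxidation by degradation and rebuilding of the terminal alkene.
- NBS in aqueous THF at 0 °C should add selectively to the terminal alkene to give racemic (6E,10E)-3-bromo-2,6,10-trimethyl-15-(trimethylsilyl)pentadeca-6,10-dien-14-yn-2-ol F3.
- NaH in THF closes it to racemic [(5E,9E)-12-(3,3-dimethyloxiran-2-yl)-6,10-dimethyldodeca-5,9-dien-1-ynyl]trimethylsilane F4.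
- Periodic acid in THF/Et2O cleaves the epoxide to (4E,8E)-4,8-dimethyl-13-(trimethylsilyl)trideca-4,8-dien-12-ynal F5.
- Wittig reaction with Ph3P=C(CH3)CO2Et in CH2Cl2 should give ethyl (2E,6E,10E)-2,6,10-trimethyl-15-(trimethylsilyl)pentadeca-2,6,10-trien-14-ynoate F6.
- i-Bu2AlH in CH2Cl2 at −78 °C reduces the ester to 13.

Step 19. Zinc insertion may be slow or the alkylzinc may be protonated, and β-hydride elimination from the alkylpalladium intermediate may compete with reductive elimination, wasting both advanced iodides. The fallback sets out from 9 and comes back at 25, using a B-alkyl Suzuki–Miyaura coupling. Addition of t-BuLi to a mixture of 9 and 9-methoxy-9-borabicyclo[3.3.1]nonane in Et2O/THF at −78 °C traps the alkyllithium as it forms, giving lithium {2-[(2R)-6-(tert-butyldimethylsilyloxy)-2,7,8-trimethylchroman-2-yl]ethyl}(methoxy)(cyclooctane-1,5-diyl)borate F7. Coupling of F7 with 23 under Pd(dppf)Cl2 and aqueous K3PO4 in DMF at rt should give 25.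

**Further compounds**

F1 | step 6 | methyl (2E)-4-[(2S)-6-(tert-butyldimethylsilyloxy)-2,7,8-trimethylchroman-2-yl]but-2-enoate | COC(=O)/C=C/C[C@]1(C)CCc2cc(O[Si](C)(C)C(C)(C)C)c(C)c(C)c2O1
F2 | step 6 | 2-[(2S)-6-(tert-butyldimethylsilyloxy)-2,7,8-trimethylchroman-2-yl]acetaldehyde | O=CC[C@]1(C)CCc2cc(O[Si](C)(C)C(C)(C)C)c(C)c(C)c2O1
F3 | step 11 | racemic (6E,10E)-3-bromo-2,6,10-trimethyl-15-(trimethylsilyl)pentadeca-6,10-dien-14-yn-2-ol | CC(C)(O)C(Br)CC/C(C)=C/CC/C(C)=C/CCC#C[Si](C)(C)C
F4 | step 11 | racemic [(5E,9E)-12-(3,3-dimethyloxiran-2-yl)-6,10-dimethyldodeca-5,9-dien-1-ynyl]trimethylsilane | CC1(C)OC1CC/C(C)=C/CC/C(C)=C/CCC#C[Si](C)(C)C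
F5 | step 11 | (4E,8E)-4,8-dimethyl-13-(trimethylsilyl)trideca-4,8-dien-12-ynal | O=CCC/C(C)=C/CC/C(C)=C/CCC#C[Si](C)(C)C
F6 | step 11 | ethyl (2E,6E,10E)-2,6,10-trimethyl-15-(trimethylsilyl)pentadeca-2,6,10-trien-14-ynoate | CCOC(=O)/C(C)=C/CC/C(C)=C/CC/C(C)=C/CCC#C[Si](C)(C)C
F7 | step 19 | lithium {2-[(2R)-6-(tert-butyldimethylsilyloxy)-2,7,8-trimethylchroman-2-yl]ethyl}(methoxy)(cyclooctane-1,5-diyl)borate | [Li+].CO[B-]1(CC[C@]2(C)CCc3cc(O[Si](C)(C)C(C)(C)C)c(C)c(C)c3O2)C2CCCC1CCC2
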